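I charged each flask with 0.25 M of starting material and no dissolved reagent, so the reagent had to enter through the gas.

| flask | starting material | gas | temperature | time |
|---|---|---|---|---|
| grey | 0.25 M | 150 mM (held) | 5 °C | 2.0 d |
| amber | 0.25 M | 150 mM (held) | 30 °C | 2.0 d |
| ochre | 0.25 M | 150 mM (held) | −20 °C | 2.0 d |

    starting material + reagent → first product + released group (k1 = 0.39 M⁻¹ h⁻¹, Ea1 = 55.0 kJ mol⁻¹)
    reagent + first product → bis adduct + released group (k2 = 0.81 M⁻¹ h⁻¹, Ea2 = 46.0 kJ mol⁻¹)
    starting material + released group → side product (k3 = 0.20 M⁻¹ h⁻¹, Ea3 = 50.0 kJ mol⁻¹)
    gas ⇌ reagent, rate k4*(csat - [reagent]) (k4 = 0.011 h⁻¹, csat = 150 mM)
    starting material ⇌ dormant form (K5 = 10, k5 = 0.016 h⁻¹, Ea5 = 78.0 kJ mol⁻¹, ΔH5 = −65.0 kJ mol⁻¹)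
    (constants at −20 °C)

- at the start none of reagent is dissolved
- the list of constants is for −20 °C, to be carried to other temperatures by the activation energies and enthalpies

- which flask leads in share of first product in all that became first product or bis adduct or side product ("all alike" within 1.5 percentage points) (grey / amber / ochre / all alike)
- share of first product in all that became first product or bis adduct or side product, grey
- share of first product in all that became first product or bis adduct or side product, amber
- share of first product in all that became first product or bis adduct or side product, ochre

I kept my books on reagent. With none dissolved, transfer runs at 1.65 mM h⁻¹, and any dissolved reagent slows it. Over the asked time this gives an upper limit that I call the reagent budget 79.2 mM, the transfer coefficient times the saturation concentration times the time. That is 31.7% of the charge, less than the starting material, so reagent is the limiting reagent for this period.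

The budget has three entries, and they cannot exceed it:

[reagent] + [first product] + two × [bis adduct] ≤ 79.2 mM

Each mole of reagent spent also frees one released group. That group either waits or takes one starting material into side product, which gives a second book:

[side product] + [released group] = [first product] + two × [bis adduct]

If no released group waits, side product at least equals first product, and the share of first product is at most half.

How far that second book stays open is a matter of time. In ochre, which runs at the listed constants, reagent lasts about 10.3 h among the charged starting material. At that same amount, a released group lasts about 20.0 h, longer. Together they take 30.3 h, and transfer goes on to the end of the 48 h, so reagent entering late has had less than that.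

So I expected released group to be waiting in ochre at the end. Capture has an activation energy of 50.0 kJ mol⁻¹, so I expected grey and amber to come nearer to closing the second book. I stopped there, with ochre first and no shares of my own.

The forecast gave grey 32.5%, amber 36.5% and ochre 48.5%, with ochre leading. Its ground for ochre was that “released group accumulates rather than being scavenged”.

The simulation gave grey 32.5%, amber 36.5% and ochre 49.4%, so ochre led and the forecast held. At 2.00 d, ochre had taken up 71.3 mM of the 79.2 mM, less than the limit, and 0.0220 M of that was still dissolved reagent. Ochre then held 0.0316 M of released group, which was being made 2.35 times as fast as it was used up, each step taken net. A flask like ochre kept at −5 °C had the same budget, had taken up 75.2 mM of it, held 0.0279 M of released group and gave a share of 32.3%.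

(Its constants are invented; what happens was integrated by code.)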